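The earlier runs and the new flask were generated by integration from invented constants; the scatter is artificial.

| flask | substrate | remark | time |
|---|---|---|---|
| Tuesday's | 0.025 M | run made earlier |  |
| Saturday's | 0.038 M | run made earlier |  |
| flask | 0.050 M |  | 6.0 min |

| run | time / min | target / % |
|---|---|---|
| Tuesday's | 1.50 | 0.4 |
| Tuesday's | 2.00 | 0 |
| Tuesday's | 2.50 | 0.3 |
| Tuesday's | 3.00 | 0.9 |
| Tuesday's | 4.00 | 3.1 |
| Saturday's | 1.50 | 0 |
| Saturday's | 2.00 | 0.1 |
| Saturday's | 2.50 | 0.9 |
| Saturday's | 3.00 | 0.8 |
| Saturday's | 4.00 | 2.5 |

(readings scatter by 0.3 percentage points)

1. the moment within 6.0 min at which there is most target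
2. the amount of target, in percent of the substrate charged, at that time

At 2.50 min, Saturday's run, charged with 0.038 M of substrate, stood ahead of Tuesday's, charged with 0.025 M: it read 0.9% of target against 0.3%. At 4.00 min the order had turned, with 2.5% against 3.1%. The gap was 0.6 percentage points each way and each reading scatters by 0.3 points, so I treated both runs as one curve in percent of charge and applied no correction for the larger charge of the new flask.

That curve shows a lag (induction period) followed by a steep climb. The run means went from 0.600% at 2.50 min to 2.80% at 4.00 min. From these I took the rise power n, the exponent in "target grows as time to the power n", and the two means give n = 3.28. It is a reading, and its weak point is the earlier mean, whose two readings lie far apart.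

From 2.00 min to 4.00 min each mean of the two runs stood above the one before, so I placed the best moment at the limit of 6.0 min. Carrying the later mean there by n gave me 10.6%, above the forecast's 10% (range 6.5% to 18%) at 6 min (range 5.3 min to 6 min), which rested on “Nothing shows the target being consumed”.

The flask gave 10.2% at 6.00 min, with 31.3% of the charge then standing as intermediate C.

    intermediate B → intermediate C (k = 0.0140 /s)
    intermediate C → intermediate D (k = 0.00330 /s)
    substrate → intermediate A (k = 0.0310 /s)
    intermediate A → intermediate B (k = 0.00480 /s)
    2 substrate → self-condensation product (k = 0.220 /M/s)
    intermediate E → target (k = 0.0370 /s)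
    intermediate D → intermediate E (k = 0.00950 /s)

From 2.86% in the flask read at 4.0 min, the flask's own rise power up to 6.0 min was 3.14. Carrying the 0.465% of the flask stopped at 2.5 min forward by n gives 2.17% at 4.0 min, where the flask read then holds 2.86%.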